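**Plan**

1. Retrosynthesis (isochroman-1-one locants): the side-chain ester is cut at its O–CH(CH3) bond, giving a mevalonate carboxylate and a secondary mesylate. The lactone ring is then cut at two bonds at once, O2–C3 and C1–C8a, which removes C1/O2 as CO2 and leaves an aryl bromide with a tosylate on C3. Last, the aryl–CH2 bond C4a–C4 is cut to a lithiated 1,4-bis(benzyloxy)-2-bromobenzene and a seven-carbon epoxide made from an alkyne and epichlorohydrin.
2. Enabling feature: the lactone unit C1(=O)–O2 is one CO2 molecule spanning the benzene carbon C8a and the sp3 carbon C3. These two atoms are held 1,4 to each other by C4a–C4, so a carboxylate generated on C8a is placed for 6-exo-tet attack on C3. The bromine that directs construction of C4a–C4 is afterwards the metalation handle at C8a.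
3. Forward order: chain epoxide, then aryl–CH2 bond, then tosylate, then one-flask Br/Li exchange, CO2 capture and invertive lactonisation (the only ring formed). The side-chain ester follows by a second invertive carboxylate alkylation, and hydrogenolysis of the benzyl ethers ends the route.
4. Stereochemistry: C3 (R) comes from (S)-epichlorohydrin through one inversion in the key step. The side-chain carbinol (R) comes from (S)-but-3-yn-2-ol through one inversion in the esterification. The mevalonate centre (R) comes from (R)-mevalonolactone and is never touched.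

Key step: step 8

Remark: (S)-but-3-yn-2-ol, (S)-epichlorohydrin, bromohydroquinone and (R)-mevalonolactone are taken as commercial.

**Route**

Step 1
Reactants: 1 (S)-but-3-yn-2-ol
Product: 2 (S)-tert-butyl(but-3-yn-2-yloxy)dimethylsilane
Conditions: TBSCl, imidazole, DMF, 0 °C to rt
Reagents that add atoms: tert-butyldimethylsilyl chloride, CC(C)(C)[Si](C)(C)Cl
Why: Imidazole-promoted O-silylation of a secondary alcohol should proceed without touching the C–O bond, so the (S) centre is kept.

Step 2
Reactants: 2 (S)-tert-butyl(but-3-yn-2-yloxy)dimethylsilane; 3 (S)-epichlorohydrin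
Product: 5 (2S,6S)-6-[(tert-butyldimethylsilyl)oxy]-1-chlorohept-4-yn-2-ol, via lithium acetylide 4 (not isolated)
Conditions: n-BuLi, THF, −78 °C; BF3·OEt2, then 3, −78 °C; H2O
Reagents that add atoms: none
Why: BF3-promoted SN2 opening of the epoxide by the lithium acetylide (epoxide alkynylation) should occur at the unsubstituted oxirane carbon and leave the C–Cl bond alone, so the new carbinol is (S) by retention of the epichlorohydrin centre.

Step 3
Reactants: 5 (2S,6S)-6-[(tert-butyldimethylsilyl)oxy]-1-chlorohept-4-yn-2-ol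
Product: 6 (2S,6S)-6-[(tert-butyldimethylsilyl)oxy]-1-chloroheptan-2-ol
Conditions: H2 (1 atm), PtO2, EtOAc, rt
Reagents that add atoms: none
Why: Heterogeneous catalytic hydrogenation should saturate the alkyne; platinum is chosen to limit hydrogenolysis of the propargylic C–O bond, and neither stereocentre takes part.

Step 4
Reactants: 6 (2S,6S)-6-[(tert-butyldimethylsilyl)oxy]-1-chloroheptan-2-ol
Product: 7 tert-butyldimethyl{[(2S)-5-[(2S)-oxiran-2-yl]pentan-2-yl]oxy}silane
Conditions: K2CO3, MeOH, rt
Reagents that add atoms: none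
Why: Intramolecular Williamson etherification (3-exo-tet) of the chlorohydrin should close the terminal epoxide at the CH2Cl carbon, so the carbinol C–O bond and its (S) configuration are kept.

Step 5
Reactants: 8 2-bromobenzene-1,4-diol (bromohydroquinone)
Product: 9 1,4-bis(benzyloxy)-2-bromobenzene
Conditions: BnBr, K2CO3, DMF, 50 °C, under N2
Reagents that add atoms: benzyl bromide, BrCc1ccccc1
Why: Williamson O-benzylation of both phenols under carbonate base; no stereocentre is involved.

Step 6
Reactants: 9 1,4-bis(benzyloxy)-2-bromobenzene; 7 tert-butyldimethyl{[(2S)-5-[(2S)-oxiran-2-yl]pentan-2-yl]oxy}silane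
Product: 11 (2S,6S)-1-[3,6-bis(benzyloxy)-2-bromophenyl]-6-[(tert-butyldimethylsilyl)oxy]heptan-2-ol, via aryllithium 10 (not isolated)
Conditions: LiN(i-Pr)2, THF, −78 °C; BF3·OEt2, then 7, −78 °C; H2O
Reagents that add atoms: none
Why: Deprotonative ortho-lithiation should take place at the ring C–H flanked by Br and OBn, the most acidic position, at a temperature below loss of LiBr to the aryne, and BF3-promoted SN2 opening of the epoxide at its CH2 terminus then carries the (S) carbinol over unchanged from 7.

Step 7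
Reactants: 11 (2S,6S)-1-[3,6-bis(benzyloxy)-2-bromophenyl]-6-[(tert-butyldimethylsilyl)oxy]heptan-2-ol
Product: 12 (2S,6S)-1-[3,6-bis(benzyloxy)-2-bromophenyl]-6-[(tert-butyldimethylsilyl)oxy]heptan-2-yl 4-methylbenzenesulfonate
Conditions: TsCl, Et3N, DMAP (cat.), CH2Cl2, 0 °C to rt
Reagents that add atoms: p-toluenesulfonyl chloride, Cc1ccc(cc1)S(Cl)(=O)=O
Why: O-sulfonylation of the secondary alcohol proceeds with retention because the C–O bond is not broken, and a tosylate is chosen because it has no acidic α-hydrogen toward the aryllithium of the next step.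

Step 8
Reactants: 12 (2S,6S)-1-[3,6-bis(benzyloxy)-2-bromophenyl]-6-[(tert-butyldimethylsilyl)oxy]heptan-2-yl 4-methylbenzenesulfonate
Product: 15 (3R)-5,8-bis(benzyloxy)-3-[(4S)-4-[(tert-butyldimethylsilyl)oxy]pentyl]isochroman-1-one, via aryllithium 13 (not isolated), via lithium benzoate 14 (not isolated)
Conditions: t-BuLi (2.1 equiv), THF/Et2O/pentane, −100 °C; CO2 (g), −100 to −40 °C; then DMF, 50 °C
Reagents that add atoms: carbon dioxide, O=C=O
Why: Bromine–lithium exchange with two equivalents of t-BuLi at −100 °C should give aryllithium 13, which CO2 carboxylates at C8a to lithium benzoate 14, and on adding DMF and warming a carboxylate oxygen displaces the tosylate at C3 by intramolecular SN2, so the C1–C8a and O2–C3 bonds are made in one flask. The closest known reaction type is the Parham-type sequence of halogen–lithium exchange, carboxylation and cyclisation of ortho-bromophenethyl electrophiles to isochroman-1-ones, joined to the invertive O-alkylation of carboxylates by secondary sulfonates. The lactone ring closes in the 6-exo-tet mode. No new stereocentre is created: C3 goes from (S) to (R) by stereospecific Walden inversion, so its configuration is fixed by the epichlorohydrin-derived carbinol. The step needs exchange and CO2 capture to outrun 4-exo-tet alkylation, proton transfer or attack at sulfur by the aryllithium, which −100 °C and immediate carboxylation should secure. It also needs intramolecular O-alkylation to outrun attack of LiBr (which would erode the configuration by double inversion) and elimination to the styrene, which the six-membered transition state and the low basicity of the carboxylate should secure.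

Step 9
Reactants: 15 (3R)-5,8-bis(benzyloxy)-3-[(4S)-4-[(tert-butyldimethylsilyl)oxy]pentyl]isochroman-1-one
Product: 16 (3R)-5,8-bis(benzyloxy)-3-[(4S)-4-hydroxypentyl]isochroman-1-one
Conditions: HF (48% aq), MeCN, 0 °C to rt
Reagents that add atoms: none
Why: Fluoride-driven desilylation under mildly acidic conditions should free the secondary alcohol while the lactone, the benzyl ethers and both stereocentres are untouched.

Step 10
Reactants: 16 (3R)-5,8-bis(benzyloxy)-3-[(4S)-4-hydroxypentyl]isochroman-1-one
Product: 17 (2S)-5-[(3R)-5,8-bis(benzyloxy)-1-oxoisochroman-3-yl]pentan-2-yl methanesulfonate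
Conditions: MsCl, Et3N, CH2Cl2, 0 °C
Reagents that add atoms: methanesulfonyl chloride, CS(Cl)(=O)=O
Why: Mesylation of the secondary alcohol with retention prepares the carbinol carbon for SN2 displacement.

Step 11
Reactants: 17 (2S)-5-[(3R)-5,8-bis(benzyloxy)-1-oxoisochroman-3-yl]pentan-2-yl methanesulfonate; 18 (R)-mevalonolactone
Product: 20 (2R)-5-[(3R)-5,8-bis(benzyloxy)-1-oxoisochroman-3-yl]pentan-2-yl (3R)-3,5-dihydroxy-3-methylpentanoate, via cesium mevalonate 19 (not isolated)
Conditions: 18 (2.2 equiv), CsOH·H2O (2.0 equiv), MeOH/H2O, rt, concentrated to the dry salt; then 17, DMF, 45 °C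
Reagents that add atoms: cesium hydroxide, [Cs+].[OH-]
Why: Saponification of the lactone with slightly less than one equivalent of CsOH gives the cesium carboxylate free of hydroxide, and its SN2 O-alkylation by the secondary mesylate in DMF (cesium carboxylate displacement) should invert the carbinol from (S) to (R), the unprotected primary and tertiary hydroxyls being far weaker nucleophiles than the carboxylate and the mevalonate centre not being involved.

Step 12
Reactants: 20 (2R)-5-[(3R)-5,8-bis(benzyloxy)-1-oxoisochroman-3-yl]pentan-2-yl (3R)-3,5-dihydroxy-3-methylpentanoate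
Product: 21 (2R)-5-[(3R)-5,8-dihydroxy-1-oxoisochroman-3-yl]pentan-2-yl (3R)-3,5-dihydroxy-3-methylpentanoate
Conditions: H2 (1 atm), Pd/C, EtOAc, rt; work-up under N2
Reagents that add atoms: none
Why: Catalytic hydrogenolysis of the two aryl benzyl ethers under neutral conditions should spare both esters and the homobenzylic lactone C–O bond, and no stereocentre is affected.

**Compound list**

1 | (S)-but-3-yn-2-ol | C[C@H](O)C#C | starting material
2 | (S)-tert-butyl(but-3-yn-2-yloxy)dimethylsilane | C[C@H](O[Si](C)(C)C(C)(C)C)C#C | intermediate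
3 | (S)-epichlorohydrin, (2S)-2-(chloromethyl)oxirane | ClC[C@@H]1CO1 | starting material
4 | [(3S)-3-[(tert-butyldimethylsilyl)oxy]but-1-yn-1-yl]lithium (lithium acetylide of 2, not isolated) | C[C@H](O[Si](C)(C)C(C)(C)C)C#C[Li] | intermediate
5 | (2S,6S)-6-[(tert-butyldimethylsilyl)oxy]-1-chlorohept-4-yn-2-ol | C[C@H](O[Si](C)(C)C(C)(C)C)C#CC[C@H](O)CCl | intermediate
6 | (2S,6S)-6-[(tert-butyldimethylsilyl)oxy]-1-chloroheptan-2-ol | C[C@H](O[Si](C)(C)C(C)(C)C)CCC[C@H](O)CCl | intermediate
7 | tert-butyldimethyl{[(2S)-5-[(2S)-oxiran-2-yl]pentan-2-yl]oxy}silane | C[C@H](O[Si](C)(C)C(C)(C)C)CCC[C@H]1CO1 | intermediate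
8 | 2-bromobenzene-1,4-diol (bromohydroquinone) | Oc1ccc(O)c(Br)c1 | starting material
9 | 1,4-bis(benzyloxy)-2-bromobenzene | Brc1cc(OCc2ccccc2)ccc1OCc1ccccc1 | intermediate
10 | [3,6-bis(benzyloxy)-2-bromophenyl]lithium (not isolated) | [Li]c1c(Br)c(OCc2ccccc2)ccc1OCc1ccccc1 | intermediate
11 | (2S,6S)-1-[3,6-bis(benzyloxy)-2-bromophenyl]-6-[(tert-butyldimethylsilyl)oxy]heptan-2-ol | C[C@H](O[Si](C)(C)C(C)(C)C)CCC[C@H](O)Cc1c(Br)c(OCc2ccccc2)ccc1OCc1ccccc1 | intermediate
12 | (2S,6S)-1-[3,6-bis(benzyloxy)-2-bromophenyl]-6-[(tert-butyldimethylsilyl)oxy]heptan-2-yl 4-methylbenzenesulfonate | C[C@H](O[Si](C)(C)C(C)(C)C)CCC[C@H](OS(=O)(=O)c1ccc(C)cc1)Cc1c(Br)c(OCc2ccccc2)ccc1OCc1ccccc1 | intermediate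
13 | {3,6-bis(benzyloxy)-2-[(2S,6S)-6-[(tert-butyldimethylsilyl)oxy]-2-(tosyloxy)heptyl]phenyl}lithium (not isolated) | C[C@H](O[Si](C)(C)C(C)(C)C)CCC[C@H](OS(=O)(=O)c1ccc(C)cc1)Cc1c([Li])c(OCc2ccccc2)ccc1OCc1ccccc1 | intermediate
14 | lithium 3,6-bis(benzyloxy)-2-[(2S,6S)-6-[(tert-butyldimethylsilyl)oxy]-2-(tosyloxy)heptyl]benzoate (not isolated) | C[C@H](O[Si](C)(C)C(C)(C)C)CCC[C@H](OS(=O)(=O)c1ccc(C)cc1)Cc1c(C(=O)[O-])c(OCc2ccccc2)ccc1OCc1ccccc1.[Li+] | intermediate
15 | (3R)-5,8-bis(benzyloxy)-3-[(4S)-4-[(tert-butyldimethylsilyl)oxy]pentyl]isochroman-1-one | C[C@H](O[Si](C)(C)C(C)(C)C)CCC[C@@H]1Cc2c(OCc3ccccc3)ccc(OCc3ccccc3)c2C(=O)O1 | intermediate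
16 | (3R)-5,8-bis(benzyloxy)-3-[(4S)-4-hydroxypentyl]isochroman-1-one | C[C@H](O)CCC[C@@H]1Cc2c(OCc3ccccc3)ccc(OCc3ccccc3)c2C(=O)O1 | intermediate
17 | (2S)-5-[(3R)-5,8-bis(benzyloxy)-1-oxoisochroman-3-yl]pentan-2-yl methanesulfonate | C[C@H](OS(C)(=O)=O)CCC[C@@H]1Cc2c(OCc3ccccc3)ccc(OCc3ccccc3)c2C(=O)O1 | intermediate
18 | (R)-mevalonolactone, (4R)-4-hydroxy-4-methyloxan-2-one | C[C@@]1(O)CCOC(=O)C1 | starting material
19 | cesium (3R)-3,5-dihydroxy-3-methylpentanoate (not isolated) | C[C@@](O)(CCO)CC(=O)[O-].[Cs+] | intermediate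
20 | (2R)-5-[(3R)-5,8-bis(benzyloxy)-1-oxoisochroman-3-yl]pentan-2-yl (3R)-3,5-dihydroxy-3-methylpentanoate | C[C@H](CCC[C@@H]1Cc2c(OCc3ccccc3)ccc(OCc3ccccc3)c2C(=O)O1)OC(=O)C[C@](C)(O)CCO | intermediate
21 | (2R)-5-[(3R)-5,8-dihydroxy-1-oxoisochroman-3-yl]pentan-2-yl (3R)-3,5-dihydroxy-3-methylpentanoate | C[C@H](CCC[C@@H]1Cc2c(O)ccc(O)c2C(=O)O1)OC(=O)C[C@](C)(O)CCO | target

**Step count**

Total: 12 steps. Longest linear sequence: 11 steps (steps 1–4 and 6–12, from compound 1); step 5 is a one-step branch.

**Steps most likely to fail**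

First, the key step (step 8). The aryllithium may be consumed before CO2 capture by intramolecular alkylation at the tosylate carbon, by proton transfer or by attack at sulfur, and elimination may compete with substitution during the warm phase. The fallback separates inversion from ring closure; it sets out from alcohol 11 and comes back to the route at lactone 15. Mitsunobu inversion of 11 with 4-nitrobenzoic acid (PPh3, DIAD, THF, 0 °C) should give (2R,6S)-1-[3,6-bis(benzyloxy)-2-bromophenyl]-6-[(tert-butyldimethylsilyl)oxy]heptan-2-yl 4-nitrobenzoate F1. Methanolysis (K2CO3, MeOH) should give the epimeric alcohol (2R,6S)-1-[3,6-bis(benzyloxy)-2-bromophenyl]-6-[(tert-butyldimethylsilyl)oxy]heptan-2-ol F2. Palladium-catalysed carbonylative lactonisation of F2 (Pd(OAc)2, Xantphos, CO 1 atm, Et3N, toluene, 100 °C) forms the acyl C–O bond with retention at the carbinol and should give 15.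

Second, the esterification (step 11). β-Elimination of the secondary mesylate may compete with substitution, and the new δ-hydroxy ester may undergo intramolecular transesterification back to mevalonolactone with release of the secondary alcohol. The fallback protects the primary hydroxyl and activates the alcohol instead of the sulfonate; it sets out from alcohol 16 and salt 19 and comes back at 20. Silylation of 19 (TBSCl, imidazole, DMF) should give tert-butyldimethylsilyl (3R)-5-[(tert-butyldimethylsilyl)oxy]-3-hydroxy-3-methylpentanoate F3. Cleavage of the silyl ester (K2CO3, THF/H2O, then pH 5) should give (3R)-5-[(tert-butyldimethylsilyl)oxy]-3-hydroxy-3-methylpentanoic acid F4. Mitsunobu esterification of 16 with F4 (PPh3, DIAD, toluene, 0 °C) inverts the carbinol and should give (2R)-5-[(3R)-5,8-bis(benzyloxy)-1-oxoisochroman-3-yl]pentan-2-yl (3R)-5-[(tert-butyldimethylsilyl)oxy]-3-hydroxy-3-methylpentanoate F5. Buffered HF·pyridine in THF/pyridine should then remove the primary silyl ether to give 20.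

Third, the aryl–CH2 bond formation (step 6). Loss of LiBr from the ortho-bromoaryllithium (aryne formation) may outrun the epoxide opening, and the opening may be slow because BF3 is bound by the amine. The fallback separates metalation from C–C bond formation; it sets out from 9 and comes back at 11. Aryllithium 10 is quenched at −78 °C with I2, which should give 1,4-bis(benzyloxy)-2-bromo-3-iodobenzene F6. Iodine–magnesium exchange (i-PrMgCl·LiCl, THF, −40 °C) should give [3,6-bis(benzyloxy)-2-bromophenyl]magnesium chloride F7, which loses halide far less readily than the lithium species. CuI-catalysed opening of epoxide 7 (10 mol %, −30 °C) at its CH2 terminus should then give 11.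

**Further compounds**

F1 | step 8 | (2R,6S)-1-[3,6-bis(benzyloxy)-2-bromophenyl]-6-[(tert-butyldimethylsilyl)oxy]heptan-2-yl 4-nitrobenzoate | C[C@H](O[Si](C)(C)C(C)(C)C)CCC[C@@H](OC(=O)c1ccc(cc1)[N+](=O)[O-])Cc1c(Br)c(OCc2ccccc2)ccc1OCc1ccccc1
F2 | step 8 | (2R,6S)-1-[3,6-bis(benzyloxy)-2-bromophenyl]-6-[(tert-butyldimethylsilyl)oxy]heptan-2-ol | C[C@H](O[Si](C)(C)C(C)(C)C)CCC[C@@H](O)Cc1c(Br)c(OCc2ccccc2)ccc1OCc1ccccc1
F3 | step 11 | tert-butyldimethylsilyl (3R)-5-[(tert-butyldimethylsilyl)oxy]-3-hydroxy-3-methylpentanoate | C[C@@](O)(CCO[Si](C)(C)C(C)(C)C)CC(=O)O[Si](C)(C)C(C)(C)C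
F4 | step 11 | (3R)-5-[(tert-butyldimethylsilyl)oxy]-3-hydroxy-3-methylpentanoic acid | C[C@@](O)(CCO[Si](C)(C)C(C)(C)C)CC(=O)O
F5 | step 11 | (2R)-5-[(3R)-5,8-bis(benzyloxy)-1-oxoisochroman-3-yl]pentan-2-yl (3R)-5-[(tert-butyldimethylsilyl)oxy]-3-hydroxy-3-methylpentanoate | C[C@H](CCC[C@@H]1Cc2c(OCc3ccccc3)ccc(OCc3ccccc3)c2C(=O)O1)OC(=O)C[C@](C)(O)CCO[Si](C)(C)C(C)(C)C
F6 | step 6 | 1,4-bis(benzyloxy)-2-bromo-3-iodobenzene | Ic1c(Br)c(OCc2ccccc2)ccc1OCc1ccccc1
F7 | step 6 | [3,6-bis(benzyloxy)-2-bromophenyl]magnesium chloride | Cl[Mg]c1c(Br)c(OCc2ccccc2)ccc1OCc1ccccc1
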